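## Retrosynthetic overview

- Ring C (the γ-pyrone) is the only ring built, and it is formed last by acid cyclodehydration of a 2-prenyl-1,3-diketone, with the MOM groups removed in the same operation.
- The diketone is cut at the future C2–C3 bond into an A-ring ketone (C13 skeleton, prenyl already on the α-carbon) and a B-ring N-acylbenzotriazole (C12 skeleton), joined by enolate acylation in the penultimate step.
- A-ring ketone: resorcinol → bis-MOM ether → Ir C–H borylation/oxidation (third oxygen) → tris-MOM ether → ortho-lithiation and Weinreb acylation → chelation-controlled removal of one ortho MOM. The Weinreb amide comes from a Johnson–Claisen rearrangement.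
- B-ring acyl donor: the same bis-MOM resorcinol → ortho-lithiation/prenylation at C2 → ortho-lithiation/carboxylation at C4 → benzotriazolide.
- Both benzene rings are bought as resorcinol; no ring other than ring C is constructed.

Assumption: the target has no stereocentres and no E/Z-stereogenic alkenes (both prenyl alkenes end in CMe2), so it is achiral and no enantiocontrol is needed.

## Route

**Step 1**
Reactants: 1 resorcinol (benzene-1,3-diol)
Product: 2, 1,3-bis(methoxymethoxy)benzene
Conditions: NaH, MOMCl, DMF, 0 °C → rt
Reagents that add atoms: chloromethyl methyl ether (MOMCl), COCCl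
Why: Williamson-type O-alkylation of both phenoxides; the MOM ethers protect the phenols and serve as ortho-directing groups later.

**Step 2**
Reactants: 2, 1,3-bis(methoxymethoxy)benzene; 3 prenyl bromide (1-bromo-3-methylbut-2-ene)
Product: 4, 1,3-bis(methoxymethoxy)-2-(3-methylbut-2-en-1-yl)benzene
Conditions: n-BuLi, THF, 0 °C → rt; CuI, −78 °C; then 3, −78 °C → rt
Reagents that add atoms: none beyond reactant 3 (CC(C)=CCBr)
Why: Directed ortho-metalation occurs at C2 between the two cooperating OMOM groups, and the aryl-copper species alkylates prenyl bromide at the primary carbon (SN2, linear prenyl).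

**Step 3**
Reactants: 4, 1,3-bis(methoxymethoxy)-2-(3-methylbut-2-en-1-yl)benzene
Product: 5, 2,4-bis(methoxymethoxy)-3-(3-methylbut-2-en-1-yl)benzoic acid
Conditions: n-BuLi, TMEDA, THF, −20 → 0 °C; CO2, −78 °C → rt; aq. NaH2PO4 (pH ≈ 4) work-up
Reagents that add atoms: carbon dioxide, O=C=O
Why: A second directed ortho-metalation (C4 and C6 are equivalent) followed by carboxylation; the mildly acidic work-up leaves the MOM acetals intact.

**Step 4**
Reactants: 5, 2,4-bis(methoxymethoxy)-3-(3-methylbut-2-en-1-yl)benzoic acid
Product: 6, 1-[2,4-bis(methoxymethoxy)-3-(3-methylbut-2-en-1-yl)benzoyl]-1H-benzotriazole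
Conditions: 1H-benzotriazole, EDC·HCl, CH2Cl2, rt
Reagents that add atoms: 1H-benzotriazole, c1ccc2[nH]nnc2c1
Why: Carbodiimide activation gives a bench-stable, neutral acyl donor without generating HCl, which an acid chloride preparation would produce and which would threaten the ortho-MOM group.

**Step 5**
Reactants: 2, 1,3-bis(methoxymethoxy)benzene
Product: 7, 3,5-bis(methoxymethoxy)phenol
Conditions: [Ir(OMe)(cod)]2 (1.5 mol %), dtbpy (3 mol %), B2pin2, THF, 80 °C; then aq. NaOH, H2O2, 0 °C → rt (one pot)
Reagents that add atoms: hydrogen peroxide, OO (source of the phenol oxygen); bis(pinacolato)diboron, CC1(C)OB(OC1(C)C)B1OC(C)(C)C(C)(C)O1 (boron is replaced in the same pot)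
Why: Sterically controlled Ir-catalysed C–H borylation attacks C5, the only C–H not ortho to a substituent, and basic peroxide oxidation converts the aryl boronate to the phenol without harming the MOM ethers.

**Step 6**
Reactants: 7, 3,5-bis(methoxymethoxy)phenol
Product: 8, 1,3,5-tris(methoxymethoxy)benzene
Conditions: NaH, MOMCl, DMF, 0 °C → rt
Reagents that add atoms: chloromethyl methyl ether (MOMCl), COCCl
Why: O-alkylation gives a C3-symmetric arene in which every ring C–H is flanked by two directing groups, so the next lithiation has a single possible outcome.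

**Step 7**
Reactants: 9, 2-methylbut-3-en-2-ol; 10 trimethyl orthoacetate
Product: 11, methyl 5-methylhex-4-enoate
Conditions: EtCO2H (cat.), neat, 140 °C (sealed tube, MeOH vented/distilled)
Reagents that add atoms: none
Why: Johnson–Claisen rearrangement; the [3,3] shift of the mixed ketene acetal moves the alkene to the trisubstituted (prenyl-type) position and delivers the γ,δ-unsaturated ester.

**Step 8**
Reactants: 11, methyl 5-methylhex-4-enoate
Product: 12, N-methoxy-N,5-dimethylhex-4-enamide
Conditions: MeNH(OMe)·HCl, i-PrMgCl, THF, −20 °C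
Reagents that add atoms: N,O-dimethylhydroxylamine hydrochloride, CNOC.Cl
Why: Direct ester aminolysis by the magnesium amide gives the Weinreb amide, which is needed to stop the next acylation at the ketone stage.

**Step 9**
Reactants: 8, 1,3,5-tris(methoxymethoxy)benzene; 12, N-methoxy-N,5-dimethylhex-4-enamide
Product: 13, 5-methyl-1-[2,4,6-tris(methoxymethoxy)phenyl]hex-4-en-1-one
Conditions: n-BuLi, THF, 0 °C → rt; then 12, −78 → 0 °C; aq. NH4Cl
Reagents that add atoms: none
Why: Directed ortho-metalation followed by Weinreb ketone synthesis; the chelated tetrahedral intermediate prevents over-addition.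

**Step 10**
Reactants: 13, 5-methyl-1-[2,4,6-tris(methoxymethoxy)phenyl]hex-4-en-1-one
Product: 14, 1-[2-hydroxy-4,6-bis(methoxymethoxy)phenyl]-5-methylhex-4-en-1-one
Conditions: MgBr2·OEt2 (≈2 equiv), Et2O/CH2Cl2, 0 °C → rt, monitored
Reagents that add atoms: none
Why: Chelation-controlled acetal cleavage; Mg bound between the ketone oxygen and an ortho MOM oxygen activates only that acetal (the two ortho groups are equivalent), and the resulting Mg phenoxide–ketone chelate disfavours a second cleavage, while the non-protic conditions spare the alkene.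

**Step 11 (fragment coupling)**
Reactants: 14, 1-[2-hydroxy-4,6-bis(methoxymethoxy)phenyl]-5-methylhex-4-en-1-one; 6, 1-[2,4-bis(methoxymethoxy)-3-(3-methylbut-2-en-1-yl)benzoyl]-1H-benzotriazole
Product: 15, 1-[2,4-bis(methoxymethoxy)-3-(3-methylbut-2-en-1-yl)phenyl]-3-[2-hydroxy-4,6-bis(methoxymethoxy)phenyl]-2-(3-methylbut-2-en-1-yl)propane-1,3-dione (racemic at C2, keto/enol/hemiketal mixture, used crude)
Conditions: LiHMDS (3.5 equiv), THF, −78 °C; then 6, −78 °C → rt; aq. NH4Cl
Reagents that add atoms: none
Why: Claisen-type acylation of the phenoxide/enolate dianion; any O-aryl ester formed first undergoes in-situ Baker–Venkataraman acyl transfer under the excess base, so both pathways lead to the same diketone enolate, and the C2 stereocentre is inconsequential because it is destroyed in the next step.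

**Step 12**
Reactants: 15, the 2-prenyl-1,3-diketone above
Product: 16, Kuwanon T, 2-[2,4-dihydroxy-3-(3-methylbut-2-en-1-yl)phenyl]-5,7-dihydroxy-3-(3-methylbut-2-en-1-yl)-4H-chromen-4-one
Conditions: HCl (≈2 M, from AcCl/MeOH), MeOH/THF, 45–50 °C, short reaction time
Reagents that add atoms: none
Why: Acid cyclodehydration closes the already free A-ring 2-OH onto the B-ring carbonyl and aromatises to the γ-pyrone while the B-ring 2'-oxygen is still masked, which fixes the regiochemistry; methanolysis of the four MOM acetals then completes the target.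

## Compound list

1 | resorcinol | Oc1cccc(O)c1 | starting material
2 | 1,3-bis(methoxymethoxy)benzene | COCOc1cccc(OCOC)c1 | intermediate
3 | prenyl bromide (1-bromo-3-methylbut-2-ene) | CC(C)=CCBr | starting material
4 | 1,3-bis(methoxymethoxy)-2-(3-methylbut-2-en-1-yl)benzene | COCOc1cccc(OCOC)c1CC=C(C)C | intermediate
5 | 2,4-bis(methoxymethoxy)-3-(3-methylbut-2-en-1-yl)benzoic acid | COCOc1ccc(C(=O)O)c(OCOC)c1CC=C(C)C | intermediate
6 | 1-[2,4-bis(methoxymethoxy)-3-(3-methylbut-2-en-1-yl)benzoyl]-1H-benzotriazole | COCOc1ccc(C(=O)n2nnc3ccccc32)c(OCOC)c1CC=C(C)C | intermediate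
7 | 3,5-bis(methoxymethoxy)phenol | COCOc1cc(O)cc(OCOC)c1 | intermediate
8 | 1,3,5-tris(methoxymethoxy)benzene | COCOc1cc(OCOC)cc(OCOC)c1 | intermediate
9 | 2-methylbut-3-en-2-ol | CC(C)(O)C=C | starting material
10 | trimethyl orthoacetate | CC(OC)(OC)OC | starting material
11 | methyl 5-methylhex-4-enoate | COC(=O)CCC=C(C)C | intermediate
12 | N-methoxy-N,5-dimethylhex-4-enamide | CON(C)C(=O)CCC=C(C)C | intermediate
13 | 5-methyl-1-[2,4,6-tris(methoxymethoxy)phenyl]hex-4-en-1-one | COCOc1cc(OCOC)c(C(=O)CCC=C(C)C)c(OCOC)c1 | intermediate
14 | 1-[2-hydroxy-4,6-bis(methoxymethoxy)phenyl]-5-methylhex-4-en-1-one | COCOc1cc(O)c(C(=O)CCC=C(C)C)c(OCOC)c1 | intermediate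
15 | 1-[2,4-bis(methoxymethoxy)-3-prenylphenyl]-3-[2-hydroxy-4,6-bis(methoxymethoxy)phenyl]-2-prenylpropane-1,3-dione (racemic) | COCOc1cc(O)c(C(=O)C(CC=C(C)C)C(=O)c2ccc(OCOC)c(CC=C(C)C)c2OCOC)c(OCOC)c1 | intermediate
16 | Kuwanon T | CC(C)=CCc1c(O)ccc(-c2oc3cc(O)cc(O)c3c(=O)c2CC=C(C)C)c1O | target

## Summary

Total step count: 12.
Longest linear sequence: 7 steps (1 → 5 → 6 → 9 → 10 → 11 → 12, from resorcinol). The B-ring branch (steps 1, 2, 3, 4, 11, 12) and the side-chain branch (steps 7, 8, 9, 10, 11, 12) are 6 steps each.

Three steps most likely to fail, each with a fallback: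

1. **Step 10, selective removal of one ortho MOM.** Over-cleavage or poor selectivity is possible. Fallback: avoid the tris-MOM intermediate altogether. Ortho-formylate phenol 7 (MgCl2, Et3N, paraformaldehyde) to 2-hydroxy-4,6-bis(methoxymethoxy)benzaldehyde, add 4-methylpent-3-enylmagnesium bromide, and oxidise the benzylic alcohol (MnO2 or DMP) to 14. The free ortho OH is then present from the start.

2. **Step 11, acylation of the hindered α-branched enolate.** Enol-ester formation or incomplete acyl transfer could lower the yield. Fallback: couple before the prenyl group is in place. Make 1-[2-hydroxy-4,6-bis(methoxymethoxy)phenyl]ethanone (8 + N-methoxy-N-methylacetamide, then mono-deprotection), esterify with acid 5 (EDC/DMAP), run a classical Baker–Venkataraman rearrangement (KOH/pyridine), then C-prenylate the 1,3-diketone (prenyl bromide, K2CO3) before ring closure.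

3. **Step 12, acidic cyclisation and global deprotection.** The 3'-prenyl group sits between two phenols and could cyclise to a chroman or hydrate. Fallback: carry SEM ethers in place of MOM (SEMCl in steps 1 and 6; they also direct lithiation). Close ring C under buffered conditions (NaOAc/AcOH, 80 °C) to the protected flavone, then deprotect with fluoride (TBAF, DMPU, 60–80 °C), so the free prenylphenols never meet strong acid.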